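**Retrosynthetic overview**

1. Target ⇒ hydrogenolysis of the two benzyl ethers of its 5,7-di-O-benzyl derivative (last step, no ring formed).
2. Key disconnection: the diaryl ether C8–O bond, made by joining the C8–H of 5,7-di-O-benzylacacetin to the 4'-OH of genkwanin in one pot (transient aryl-λ3-iodane, then Cu-catalysed C–O coupling).
3. 5,7-Di-O-benzylacacetin ⇒ acacetin ⇒ 2',4',6'-trihydroxyacetophenone + 4-methoxybenzoyl chloride (1,3-diketone, cyclodehydration).
4. Genkwanin ⇒ apigenin (selective 7-O-methylation).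
5. Ring order: only the pyranone ring of flavone I is built (step 1); flavone II comes with all its rings from apigenin; the two flavones are joined afterwards.

Assumption: the target has no stereocentre and no stable stereoaxis, so it is one achiral compound and no step needs stereocontrol.

**Route**

Step 1
Reactants: 1 2',4',6'-trihydroxyacetophenone (anhydrous); 2 4-methoxybenzoyl chloride
Product: 4 acacetin (5,7-dihydroxy-2-(4-methoxyphenyl)-4H-chromen-4-one), via diketone 3 (not isolated)
Conditions: LiHMDS (5 equiv), THF, −78 °C; then 2 (1.0 equiv), −78 °C → rt; aq HCl; crude in AcOH, H2SO4 (cat.), 95 °C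
Reagents that add atoms: none
Why: Excess LiHMDS gives the phenoxide/enolate polyanion of 1, whose methyl-ketone enolate carbon is acylated by 2 (crossed Claisen acylation, a one-pot Baker–Venkataraman equivalent), and the 1,3-diketone 3 closes the pyranone ring by acid-catalysed cyclodehydration.

Step 2
Reactants: 4 acacetin
Product: 5 5,7-bis(benzyloxy)-2-(4-methoxyphenyl)-4H-chromen-4-one
Conditions: BnBr (3 equiv), K2CO3 (4 equiv), DMF, 80 °C
Reagents that add atoms: benzyl bromide, BrCc1ccccc1
Why: Williamson ether synthesis; the acidic 7-OH reacts at once and the hydrogen-bonded 5-OH under excess reagent and heat, and capping 5-OH is what later sends electrophiles to C8 instead of C6.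

Step 3
Reactants: 6 apigenin
Product: 7 genkwanin (5-hydroxy-2-(4-hydroxyphenyl)-7-methoxy-4H-chromen-4-one)
Conditions: K2CO3 (1.05 equiv), MeI (1.1 equiv), DMF, 0 °C → rt
Reagents that add atoms: iodomethane, CI
Why: Williamson etherification under mono-anion control; the 7-OH (para to the C4 carbonyl, a vinylogous acid) is the most acidic OH, the 4'-OH is less acidic and the chelated 5-OH is inert.

Step 4
Reactants: 5 5,7-bis(benzyloxy)-2-(4-methoxyphenyl)-4H-chromen-4-one; 7 genkwanin
Product: 9 5,7-bis(benzyloxy)-8-[4-(5-hydroxy-7-methoxy-4-oxo-4H-chromen-2-yl)phenoxy]-2-(4-methoxyphenyl)-4H-chromen-4-one, via iodonium tosylate 8 (not isolated)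
Conditions: (i) 2-iodo-1,3,5-triisopropylbenzene (1.05 equiv), mCPBA (0.95 equiv), TsOH·H2O (1.05 equiv), CH2Cl2/TFE 1:1, rt, 1 h; then 5, 0 °C → rt; aq NaHCO3 wash, concentrate; (ii) 7 (1.0 equiv), Cu(MeCN)4BF4 (20 mol %), Et3N (2 equiv), CH2Cl2/DMSO, rt → 40 °C
Reagents that add atoms: none
Why: Proposed new method: one-pot C8–H aryloxylation of a flavone. The Koser-type ArI(OH)OTs made in the flask attacks 5 by SEAr at C8, the site where 5,7-dialkoxyflavones are halogenated (para to 5-OBn, ortho to 7-OBn, less crowded than C6), giving the unsymmetrical diaryl-λ3-iodane 8. The Cu(I) phenoxide of 7 then adds oxidatively into the flavonyl–I bond, since the 2,4,6-triisopropylphenyl group with two ortho-isopropyls is the non-transferred dummy, and C–O reductive elimination from aryl–Cu(III)–OAr forms the ether; the chelated 5-OH of 7 does not compete. Closest known reaction type: Cu-catalysed O-arylation of phenols with unsymmetrical diaryliodonium salts and the λ3-iodane-mediated para C–H functionalisation of simple electron-rich arenes, not demonstrated at a di-ortho-oxygenated flavone C–H bond or with a flavone phenol as partner.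

Step 5
Reactants: 9 5,7-bis(benzyloxy)-8-[4-(5-hydroxy-7-methoxy-4-oxo-4H-chromen-2-yl)phenoxy]-2-(4-methoxyphenyl)-4H-chromen-4-one
Product: 10 5,7-dihydroxy-8-[4-(5-hydroxy-7-methoxy-4-oxo-4H-chromen-2-yl)phenoxy]-2-(4-methoxyphenyl)-4H-chromen-4-one (target)
Conditions: H2 (1 atm), 10% Pd/C, THF/MeOH, rt
Reagents that add atoms: none
Why: Catalytic hydrogenolysis of the two benzyl aryl ethers; the methyl ethers, the diaryl ether and the chelated phenol are inert, and the flavone C2=C3 bond is not reduced at 1 atm and rt in the time needed.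

**Compound list**

1 | 2',4',6'-trihydroxyacetophenone | CC(=O)c1c(O)cc(O)cc1O | starting material
2 | 4-methoxybenzoyl chloride | COc1ccc(C(Cl)=O)cc1 | starting material
3 | 1-(4-methoxyphenyl)-3-(2,4,6-trihydroxyphenyl)propane-1,3-dione | COc1ccc(C(=O)CC(=O)c2c(O)cc(O)cc2O)cc1 | intermediate
4 | acacetin, 5,7-dihydroxy-2-(4-methoxyphenyl)-4H-chromen-4-one | COc1ccc(-c2cc(=O)c3c(O)cc(O)cc3o2)cc1 | intermediate
5 | 5,7-bis(benzyloxy)-2-(4-methoxyphenyl)-4H-chromen-4-one | COc1ccc(-c2cc(=O)c3c(OCc4ccccc4)cc(OCc4ccccc4)cc3o2)cc1 | intermediate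
6 | apigenin, 5,7-dihydroxy-2-(4-hydroxyphenyl)-4H-chromen-4-one | O=c1cc(-c2ccc(O)cc2)oc2cc(O)cc(O)c12 | starting material
7 | genkwanin, 5-hydroxy-2-(4-hydroxyphenyl)-7-methoxy-4H-chromen-4-one | COc1cc(O)c2c(=O)cc(-c3ccc(O)cc3)oc2c1 | intermediate
8 | [5,7-bis(benzyloxy)-2-(4-methoxyphenyl)-4-oxo-4H-chromen-8-yl](2,4,6-triisopropylphenyl)iodonium 4-methylbenzenesulfonate | COc1ccc(-c2cc(=O)c3c(OCc4ccccc4)cc(OCc4ccccc4)c([I+]c4c(C(C)C)cc(C(C)C)cc4C(C)C)c3o2)cc1.Cc1ccc(S(=O)(=O)[O-])cc1 | intermediate
9 | 5,7-bis(benzyloxy)-8-[4-(5-hydroxy-7-methoxy-4-oxo-4H-chromen-2-yl)phenoxy]-2-(4-methoxyphenyl)-4H-chromen-4-one | COc1ccc(-c2cc(=O)c3c(OCc4ccccc4)cc(OCc4ccccc4)c(Oc4ccc(-c5cc(=O)c6c(O)cc(OC)cc6o5)cc4)c3o2)cc1 | intermediate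
10 | 5,7-dihydroxy-8-[4-(5-hydroxy-7-methoxy-4-oxo-4H-chromen-2-yl)phenoxy]-2-(4-methoxyphenyl)-4H-chromen-4-one | COc1ccc(-c2cc(=O)c3c(O)cc(O)c(Oc4ccc(-c5cc(=O)c6c(O)cc(OC)cc6o5)cc4)c3o2)cc1 | target

**Step count and risks**

Total step count: 5. Longest linear sequence: 4 (steps 1, 2, 4, 5).

Step 4 is the most likely to fail. The bulky iodine(III) reagent may react slowly at the di-ortho-substituted C8, the uncatalysed pathway may transfer the wrong aryl group, and the 5-hydroxy-4-keto unit of 7 may bind copper. The fallback uses known chemistry, sets out from 5 and comes back at 9. NIS with catalytic TFA in MeCN at rt iodinates 5 at C8, as is established for 5,7-dialkoxyflavones, and gives 5,7-bis(benzyloxy)-8-iodo-2-(4-methoxyphenyl)-4H-chromen-4-one F1. An Ullmann diaryl ether condensation of this iodide with 7 (CuI, picolinic acid, K3PO4, DMSO, 90 °C) then gives 9.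

Step 3 is the second risk, because 4'-O- and 7,4'-di-O-methylation can compete with the wanted 7-O-methylation. The fallback replaces acidity control by protecting-group control, sets out from 6 and comes back at 7. Ac2O in pyridine gives apigenin 5,7,4'-triacetate F2. Thiophenol and imidazole in NMP remove only the most labile 7-O-acetyl group and give 5,4'-di-O-acetylapigenin F3. Mitsunobu methylation (MeOH, PPh3, DIAD, THF) of the free 7-OH gives 5,4'-di-O-acetylgenkwanin F4. K2CO3 in MeOH at rt removes both acetates and gives 7.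

Step 2 is the third risk: the chelated 5-OH is benzylated sluggishly, and C-benzylation of the phloroglucinol-type ring can occur under forcing conditions. The fallback puts the benzyl groups on before the flavone is built, sets out from 1 and comes back at 5, passing by 4. BnBr (2.1 equiv) and K2CO3 in DMF leave the hydrogen-bonded ortho-OH free and give 1-[2,4-bis(benzyloxy)-6-hydroxyphenyl]ethan-1-one F5. Claisen–Schmidt condensation with commercial 4-methoxybenzaldehyde (KOH, EtOH, rt) gives (E)-1-[2,4-bis(benzyloxy)-6-hydroxyphenyl]-3-(4-methoxyphenyl)prop-2-en-1-one F6. Oxidative cyclisation with catalytic I2 in DMSO at 120 °C gives 5.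

**Further compounds**

F1 | step 4 | 5,7-bis(benzyloxy)-8-iodo-2-(4-methoxyphenyl)-4H-chromen-4-one | COc1ccc(-c2cc(=O)c3c(OCc4ccccc4)cc(OCc4ccccc4)c(I)c3o2)cc1
F2 | step 3 | apigenin 5,7,4'-triacetate | CC(=O)Oc1ccc(-c2cc(=O)c3c(OC(C)=O)cc(OC(C)=O)cc3o2)cc1
F3 | step 3 | 5,4'-di-O-acetylapigenin (7-OH free) | CC(=O)Oc1ccc(-c2cc(=O)c3c(OC(C)=O)cc(O)cc3o2)cc1
F4 | step 3 | 5,4'-di-O-acetylgenkwanin | CC(=O)Oc1ccc(-c2cc(=O)c3c(OC(C)=O)cc(OC)cc3o2)cc1
F5 | step 2 | 1-[2,4-bis(benzyloxy)-6-hydroxyphenyl]ethan-1-one | CC(=O)c1c(O)cc(OCc2ccccc2)cc1OCc1ccccc1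
F6 | step 2 | (E)-1-[2,4-bis(benzyloxy)-6-hydroxyphenyl]-3-(4-methoxyphenyl)prop-2-en-1-one | COc1ccc(/C=C/C(=O)c2c(O)cc(OCc3ccccc3)cc2OCc2ccccc2)cc1
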